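**Retrosynthetic overview**
- The dihydrofuran is made last from a homopropargylic alcohol (5-endo alkynol cycloisomerization), so the acid-labile enol ether never meets an acid or an oxidant.
- The C8 acetate comes from an enol acetate epoxide rearrangement; the enol acetate is trapped during the oxa-Michael spirocyclization that closes the tetrahydrofuran and sets C9.
- The C11–C12 bond comes from Michael addition of a C13-stereodefined sulfone (Sharpless epoxide) to an exo-methylene decalone; enol triflate/methyl coupling then fixes the C8=C9 alkene.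
- Rings A and B are closed together from an acyclic (E,E)-dienal by an enantioselective radical-cation (organo-SOMO) bicyclization; C4 is then set by enolate methylation.
- Ring order: A+B (one operation) → spiro-tetrahydrofuran → dihydrofuran.

Assumption: the target is the (4S,5S,8R,9S,10S,13R) isomer encoded in the SMILES; labdane numbering is used (C17 = methyl on C8, C18 = 4α-methyl, C19 = 4β-CH2O, C20 = 10β-methyl, C16 = OCH2 on C13), with α = below and β = above the decalin.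

**Route**

Step 1
Reactants: 1 geranyl acetate
Product: 2 (2E,6E)-8-hydroxy-3,7-dimethylocta-2,6-dienyl acetate
Conditions: SeO2 (0.1 equiv), t-BuOOH (2 equiv), salicylic acid (cat.), CH2Cl2, rt
Reagents that add atoms: tert-butyl hydroperoxide, CC(C)(C)OO; selenium dioxide, O=[Se]=O
Why: Riley-type SeO2 allylic hydroxylation (ene reaction then [2,3]-shift) oxidises only the (E)-methyl of the electron-rich terminal alkene, the other alkene being deactivated by the allylic acetate.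

Step 2
Reactants: 2 (2E,6E)-8-hydroxy-3,7-dimethylocta-2,6-dienyl acetate
Product: 3 (2E,6E)-8-bromo-3,7-dimethylocta-2,6-dienyl acetate
Conditions: CBr4, PPh3, CH2Cl2, 0 °C
Reagents that add atoms: tetrabromomethane, BrC(Br)(Br)Br
Why: Appel bromination converts the primary allylic alcohol into the bromide under neutral conditions without allylic transposition.

Step 3
Reactants: 3 (2E,6E)-8-bromo-3,7-dimethylocta-2,6-dienyl acetate; 4 2-(3-chloropropyl)-1,3-dioxolane
Product: 7 (2E,6E)-3,7-dimethyl-12-oxododeca-2,6-dienyl acetate, via Grignard reagent 5 (not isolated), via dioxolane acetal 6 (not isolated)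
Conditions: 4, Mg, THF, reflux; then 3, Li2CuCl4 (3 mol%), THF, −20 °C; then 2 M HCl, acetone, rt
Reagents that add atoms: water, O
Why: Kochi–Schlosser copper-catalysed Grignard coupling displaces the allylic bromide in the SN2 sense much faster than the acetate reacts at −20 °C, and acid hydrolysis of the dioxolane then frees the aldehyde.

Step 4
Reactants: 7 (2E,6E)-3,7-dimethyl-12-oxododeca-2,6-dienyl acetate
Product: 8 [(1S,4aS,5R,8aS)-5-formyl-8a-methyl-2-methylidenedecahydronaphthalen-1-yl]methyl acetate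
Conditions: (2S,5S)-2-tert-butyl-3-methyl-5-(naphthalen-1-ylmethyl)imidazolidin-4-one·CF3CO2H (30 mol%), Cu(OTf)2 (2.5 equiv), NaO2CCF3 (2 equiv), CF3CO2H (3 equiv), i-PrCN/DME, rt
Reagents that add atoms: none
Why: Proposed new method: organo-SOMO radical-cation polyene bicyclization, known with arene terminators, is extended to an olefinic terminus; the enamine radical cation is attacked at C4 on the face left open by the catalyst, the chair–chair 6-endo/6-endo cascade through the (E,E)-diene sets 5α-H, 10β-CH3 and the 9β-CH2OAc group, and the tertiary C8 radical is oxidised by carboxylate-ligated divalent copper with loss of a C17 proton to the exocyclic alkene, the closest known reactions being SOMO polyene cyclizations and Mn(OAc)3/Cu(OAc)2 oxidative radical bicyclizations.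

Step 5
Reactants: 8 [(1S,4aS,5R,8aS)-5-formyl-8a-methyl-2-methylidenedecahydronaphthalen-1-yl]methyl acetate
Product: 9 [(1S,4aR,5S,8aS)-5-formyl-5,8a-dimethyl-2-methylidenedecahydronaphthalen-1-yl]methyl acetate
Conditions: KOtBu (1.1 equiv), MeI (5 equiv), THF, 0 °C
Reagents that add atoms: iodomethane, CI
Why: C-methylation of the exocyclic aldehyde enolate occurs from the α (equatorial) face because the β face is blocked by the 1,3-diaxial C10 methyl, giving the 4α-methyl/4β-formyl quaternary centre.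

Step 6
Reactants: 9 [(1S,4aR,5S,8aS)-5-formyl-5,8a-dimethyl-2-methylidenedecahydronaphthalen-1-yl]methyl acetate
Product: 10 [(1S,4aR,5S,8aS)-5-(hydroxymethyl)-5,8a-dimethyl-2-methylidenedecahydronaphthalen-1-yl]methyl acetate
Conditions: NaBH4, MeOH, 0 °C
Reagents that add atoms: none
Why: Borohydride reduces the neopentyl aldehyde to the C19 alcohol and leaves the acetate and alkene untouched.

Step 7
Reactants: 10 [(1S,4aR,5S,8aS)-5-(hydroxymethyl)-5,8a-dimethyl-2-methylidenedecahydronaphthalen-1-yl]methyl acetate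
Product: 11 [(1S,4aR,5S,8aS)-5-{[tert-butyl(dimethyl)silyl]oxymethyl}-5,8a-dimethyl-2-methylidenedecahydronaphthalen-1-yl]methyl acetate
Conditions: TBSCl, imidazole, DMF, rt
Reagents that add atoms: tert-butyl(chloro)dimethylsilane, CC(C)(C)[Si](C)(C)Cl
Why: Standard silylation protects the C19 hydroxyl for the carbanion, oxidation and acylation steps that follow.

Step 8
Reactants: 11 [(1S,4aR,5S,8aS)-5-{[tert-butyl(dimethyl)silyl]oxymethyl}-5,8a-dimethyl-2-methylidenedecahydronaphthalen-1-yl]methyl acetate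
Product: 13 (4aR,5S,8aS)-5-{[tert-butyl(dimethyl)silyl]oxymethyl}-5,8a-dimethyl-1-methylideneoctahydronaphthalen-2(1H)-one, via keto acetate 12 (not isolated)
Conditions: O3, CH2Cl2, −78 °C; Me2S; then DBU, 0 °C
Reagents that add atoms: ozone, [O-][O+]=O
Why: Ozonolysis of the only alkene gives the C8 ketone, and E1cB loss of the β-acetoxy group then forms the C9=C11 exo-methylene enone.

Step 9
Reactants: 14 2-bromoprop-2-en-1-ol; 15 ethynyltrimethylsilane
Product: 16 2-methylidene-4-(trimethylsilyl)but-3-yn-1-ol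
Conditions: Pd(PPh3)2Cl2 (2 mol%), CuI (4 mol%), Et3N, THF, rt
Reagents that add atoms: none
Why: Sonogashira coupling of the vinyl bromide with the terminal alkyne gives the 2-alkynyl allylic alcohol.

Step 10
Reactants: 16 2-methylidene-4-(trimethylsilyl)but-3-yn-1-ol
Product: 17 {(2R)-2-[(trimethylsilyl)ethynyl]oxiran-2-yl}methanol
Conditions: Ti(OiPr)4 (10 mol%), D-(−)-diethyl tartrate (12 mol%), t-BuOOH (2 equiv), 4 Å MS, CH2Cl2, −20 °C
Reagents that add atoms: tert-butyl hydroperoxide, CC(C)(C)OO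
Why: Sharpless asymmetric epoxidation of the 2-substituted allylic alcohol with the D-tartrate delivers oxygen to the face that gives the (R)-epoxide, which becomes C13.

Step 11
Reactants: 17 {(2R)-2-[(trimethylsilyl)ethynyl]oxiran-2-yl}methanol
Product: 18 tert-butyl(dimethyl)({(2S)-2-[(trimethylsilyl)ethynyl]oxiran-2-yl}methoxy)silane
Conditions: TBSCl, imidazole, DMF, 0 °C
Reagents that add atoms: tert-butyl(chloro)dimethylsilane, CC(C)(C)[Si](C)(C)Cl
Why: Silylation of the primary hydroxyl (future O16) prevents Payne rearrangement; the descriptor changes only because the priorities change.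

Step 12
Reactants: 18 tert-butyl(dimethyl)({(2S)-2-[(trimethylsilyl)ethynyl]oxiran-2-yl}methoxy)silane
Product: 19 (2R)-1-{[tert-butyl(dimethyl)silyl]oxy}-2-[(phenylsulfanyl)methyl]-4-(trimethylsilyl)but-3-yn-2-ol
Conditions: PhSH (1.2 equiv), NaH (10 mol%), THF, 0 °C to rt
Reagents that add atoms: benzenethiol, Sc1ccccc1
Why: Thiolate opens the epoxide by SN2 at the unhindered CH2 terminus, so the quaternary carbinol centre keeps its configuration.

Step 13
Reactants: 19 (2R)-1-{[tert-butyl(dimethyl)silyl]oxy}-2-[(phenylsulfanyl)methyl]-4-(trimethylsilyl)but-3-yn-2-ol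
Product: 20 (2R)-1-{[tert-butyl(dimethyl)silyl]oxy}-2-[(phenylsulfonyl)methyl]-4-(trimethylsilyl)but-3-yn-2-ol
Conditions: mCPBA (2.2 equiv), NaHCO3, CH2Cl2, 0 °C
Reagents that add atoms: 3-chloroperoxybenzoic acid, OOC(=O)c1cccc(Cl)c1
Why: Sulfide-to-sulfone oxidation is much faster than any reaction of the silylalkyne or the tertiary alcohol.

Step 14
Reactants: 13 (4aR,5S,8aS)-5-{[tert-butyl(dimethyl)silyl]oxymethyl}-5,8a-dimethyl-1-methylideneoctahydronaphthalen-2(1H)-one; 20 (2R)-1-{[tert-butyl(dimethyl)silyl]oxy}-2-[(phenylsulfonyl)methyl]-4-(trimethylsilyl)but-3-yn-2-ol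
Product: 23 (13R)-16,19-bis(tert-butyldimethylsilyloxy)-13-hydroxy-12-(phenylsulfonyl)-15-(trimethylsilyl)-17-norlabd-8-en-14-yn-8-yl trifluoromethanesulfonate, via dilithiated sulfone 21 (not isolated), via dilithium enolate adduct 22 (not isolated)
Conditions: 20, n-BuLi (2 equiv), THF/HMPA, −78 °C; 13, −78 °C; Comins' reagent, −78 to −40 °C; AcOH
Reagents that add atoms: N-(5-chloropyridin-2-yl)-1,1,1-trifluoro-N-[(trifluoromethyl)sulfonyl]methanesulfonamide (Comins' reagent), FC(F)(F)S(=O)(=O)N(c1ccc(Cl)cn1)S(=O)(=O)C(F)(F)F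
Why: Michael addition of the α-sulfonyl carbanion to the unhindered exo-methylene carbon forms C11–C12, and O-triflation of the resulting enolate fixes the C8=C9 position (C12 is formed as a mixture and is removed in step 16).

Step 15
Reactants: 23 (13R)-16,19-bis(tert-butyldimethylsilyloxy)-13-hydroxy-12-(phenylsulfonyl)-15-(trimethylsilyl)-17-norlabd-8-en-14-yn-8-yl trifluoromethanesulfonate
Product: 24 (13R)-16,19-bis(tert-butyldimethylsilyloxy)-12-(phenylsulfonyl)-15-(trimethylsilyl)labd-8-en-14-yn-13-ol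
Conditions: MeMgBr (3 equiv), Fe(acac)3 (5 mol%), THF/NMP, −20 °C
Reagents that add atoms: methylmagnesium bromide, C[Mg]Br
Why: Iron-catalysed Kumada-type coupling of the enol triflate installs C17 and gives the tetrasubstituted C8=C9 alkene as a single regioisomer.

Step 16
Reactants: 24 (13R)-16,19-bis(tert-butyldimethylsilyloxy)-12-(phenylsulfonyl)-15-(trimethylsilyl)labd-8-en-14-yn-13-ol
Product: 25 (13R)-16,19-bis(tert-butyldimethylsilyloxy)-15-(trimethylsilyl)labd-8-en-14-yn-13-ol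
Conditions: SmI2 (4 equiv), HMPA, THF, −78 °C; MeOH
Reagents that add atoms: none
Why: Single-electron reductive desulfonylation removes the sulfone, and the free (unacylated) β-hydroxyl disfavours Julia-type elimination.

Step 17
Reactants: 25 (13R)-16,19-bis(tert-butyldimethylsilyloxy)-15-(trimethylsilyl)labd-8-en-14-yn-13-ol
Product: 26 (13R)-16,19-bis(tert-butyldimethylsilyloxy)-13-hydroxy-15-(trimethylsilyl)labd-8-en-14-yn-7-one
Conditions: CrO3, 3,5-dimethylpyrazole, CH2Cl2, −20 °C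
Reagents that add atoms: chromium trioxide, O=[Cr](=O)=O
Why: Allylic oxidation with the CrO3–dimethylpyrazole complex attacks the accessible ring methylene C7 (C11 is shielded by the adjacent quaternary C10) and gives the 8-en-7-one.

Step 18
Reactants: 26 (13R)-16,19-bis(tert-butyldimethylsilyloxy)-13-hydroxy-15-(trimethylsilyl)labd-8-en-14-yn-7-one
Product: 28 (13R)-9α,13-epoxy-16,19-bis(tert-butyldimethylsilyloxy)-15-(trimethylsilyl)labd-7-en-14-yn-7-yl acetate, via potassium enolate 27 (not isolated)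
Conditions: KN(SiMe3)2 (1.05 equiv), THF, −78 to −40 °C; then Ac2O, −78 °C
Reagents that add atoms: acetic anhydride, CC(=O)OC(C)=O
Why: The tertiary alkoxide adds 5-exo-trig (oxa-Michael) to C9 axially from the α face, anti to the C10 methyl, and O-acylation of the enolate makes the addition irreversible and gives the C7=C8 enol acetate.

Step 19
Reactants: 28 (13R)-9α,13-epoxy-16,19-bis(tert-butyldimethylsilyloxy)-15-(trimethylsilyl)labd-7-en-14-yn-7-yl acetate
Product: 30 (13R)-8β-acetoxy-9α,13-epoxy-16,19-bis(tert-butyldimethylsilyloxy)-15-(trimethylsilyl)labd-14-yn-7-one, via acetoxy epoxide 29 (not isolated)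
Conditions: dimethyldioxirane, acetone/CH2Cl2, 0 °C; then toluene, 110 °C
Reagents that add atoms: dimethyldioxirane, CC1(C)OO1
Why: Epoxidation of the enol acetate is expected from the α face (the β face carries the 1,3-related C10 methyl), and the thermal enol ester epoxide rearrangement moves the acetoxy group to C8 with inversion, giving 8β-OAc/8α-CH3 and the C7 ketone (a β-epoxide would give the same product by the acid-catalysed, retentive variant).

Step 20
Reactants: 30 (13R)-8β-acetoxy-9α,13-epoxy-16,19-bis(tert-butyldimethylsilyloxy)-15-(trimethylsilyl)labd-14-yn-7-one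
Product: 31 (13R)-8β-acetoxy-9α,13-epoxy-16,19-dihydroxylabd-14-yn-7-one
Conditions: Bu4NF, AcOH (1:1), THF, 0 °C to rt
Reagents that add atoms: none
Why: Buffered fluoride cleaves both silyl ethers and the alkynylsilane while the hindered tertiary acetate survives.

Step 21
Reactants: 31 (13R)-8β-acetoxy-9α,13-epoxy-16,19-dihydroxylabd-14-yn-7-one
Product: 32 (13R)-8β-acetoxy-9α,13:15,16-diepoxy-19-hydroxylabd-14-en-7-one (CNP0239339.1)
Conditions: Mo(CO)6 (0.3 equiv), Et3N, Et2O, hν (350 nm), rt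
Reagents that add atoms: none
Why: Endo-selective alkynol cycloisomerization through a molybdenum vinylidene (McDonald-type) adds O16 to C15 under basic, non-oxidising conditions, closing the 2,3-dihydrofuran without touching C13.

**Compound list**
1 | geranyl acetate | CC(=O)OC/C=C(\C)CCC=C(C)C | starting material
2 | (2E,6E)-8-hydroxy-3,7-dimethylocta-2,6-dienyl acetate | CC(=O)OC/C=C(\C)CC/C=C(\C)CO | intermediate
3 | (2E,6E)-8-bromo-3,7-dimethylocta-2,6-dienyl acetate | CC(=O)OC/C=C(\C)CC/C=C(\C)CBr | intermediate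
4 | 2-(3-chloropropyl)-1,3-dioxolane | ClCCCC1OCCO1 | starting material
5 | [3-(1,3-dioxolan-2-yl)propyl]magnesium chloride | Cl[Mg]CCCC1OCCO1 | intermediate
6 | (2E,6E)-11-(1,3-dioxolan-2-yl)-3,7-dimethylundeca-2,6-dienyl acetate | CC(=O)OC/C=C(\C)CC/C=C(\C)CCCCC1OCCO1 | intermediate
7 | (2E,6E)-3,7-dimethyl-12-oxododeca-2,6-dienyl acetate | CC(=O)OC/C=C(\C)CC/C=C(\C)CCCCC=O | intermediate
8 | [(1S,4aS,5R,8aS)-5-formyl-8a-methyl-2-methylidenedecahydronaphthalen-1-yl]methyl acetate (4α-CHO, 5α-H, 9α-H, 10β-CH3) | CC(=O)OC[C@H]1C(=C)CC[C@H]2[C@H](C=O)CCC[C@]12C | intermediate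
9 | [(1S,4aR,5S,8aS)-5-formyl-5,8a-dimethyl-2-methylidenedecahydronaphthalen-1-yl]methyl acetate (4α-CH3, 4β-CHO) | CC(=O)OC[C@H]1C(=C)CC[C@H]2[C@@](C)(C=O)CCC[C@]12C | intermediate
10 | [(1S,4aR,5S,8aS)-5-(hydroxymethyl)-5,8a-dimethyl-2-methylidenedecahydronaphthalen-1-yl]methyl acetate | CC(=O)OC[C@H]1C(=C)CC[C@H]2[C@@](C)(CO)CCC[C@]12C | intermediate
11 | [(1S,4aR,5S,8aS)-5-{[tert-butyl(dimethyl)silyl]oxymethyl}-5,8a-dimethyl-2-methylidenedecahydronaphthalen-1-yl]methyl acetate | CC(=O)OC[C@H]1C(=C)CC[C@H]2[C@@](C)(CO[Si](C)(C)C(C)(C)C)CCC[C@]12C | intermediate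
12 | [(1S,4aR,5S,8aS)-5-{[tert-butyl(dimethyl)silyl]oxymethyl}-5,8a-dimethyl-2-oxodecahydronaphthalen-1-yl]methyl acetate | CC(=O)OC[C@H]1C(=O)CC[C@H]2[C@@](C)(CO[Si](C)(C)C(C)(C)C)CCC[C@]12C | intermediate
13 | (4aR,5S,8aS)-5-{[tert-butyl(dimethyl)silyl]oxymethyl}-5,8a-dimethyl-1-methylideneoctahydronaphthalen-2(1H)-one | C=C1C(=O)CC[C@H]2[C@@](C)(CO[Si](C)(C)C(C)(C)C)CCC[C@]12C | intermediate
14 | 2-bromoprop-2-en-1-ol | OCC(Br)=C | starting material
15 | ethynyltrimethylsilane | C#C[Si](C)(C)C | starting material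
16 | 2-methylidene-4-(trimethylsilyl)but-3-yn-1-ol | OCC(=C)C#C[Si](C)(C)C | intermediate
17 | {(2R)-2-[(trimethylsilyl)ethynyl]oxiran-2-yl}methanol | OC[C@@]1(CO1)C#C[Si](C)(C)C | intermediate
18 | tert-butyl(dimethyl)({(2S)-2-[(trimethylsilyl)ethynyl]oxiran-2-yl}methoxy)silane | CC(C)(C)[Si](C)(C)OC[C@@]1(CO1)C#C[Si](C)(C)C | intermediate
19 | (2R)-1-{[tert-butyl(dimethyl)silyl]oxy}-2-[(phenylsulfanyl)methyl]-4-(trimethylsilyl)but-3-yn-2-ol | CC(C)(C)[Si](C)(C)OC[C@@](O)(CSc1ccccc1)C#C[Si](C)(C)C | intermediate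
20 | (2R)-1-{[tert-butyl(dimethyl)silyl]oxy}-2-[(phenylsulfonyl)methyl]-4-(trimethylsilyl)but-3-yn-2-ol | CC(C)(C)[Si](C)(C)OC[C@@](O)(CS(=O)(=O)c1ccccc1)C#C[Si](C)(C)C | intermediate
21 | C,O-dilithiated sulfone 20 | CC(C)(C)[Si](C)(C)OC[C@@](O[Li])(C([Li])S(=O)(=O)c1ccccc1)C#C[Si](C)(C)C | intermediate
22 | dilithium alkoxide–enolate Michael adduct (C8 enolate, C13 alkoxide; C12 epimers) | CC(C)(C)[Si](C)(C)OC[C@](O[Li])(C#C[Si](C)(C)C)C(CC1=C(O[Li])CC[C@H]2[C@@](C)(CO[Si](C)(C)C(C)(C)C)CCC[C@]12C)S(=O)(=O)c1ccccc1 | intermediate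
23 | (13R)-16,19-bis(tert-butyldimethylsilyloxy)-13-hydroxy-12-(phenylsulfonyl)-15-(trimethylsilyl)-17-norlabd-8-en-14-yn-8-yl trifluoromethanesulfonate (C12 epimers) | CC(C)(C)[Si](C)(C)OC[C@](O)(C#C[Si](C)(C)C)C(CC1=C(OS(=O)(=O)C(F)(F)F)CC[C@H]2[C@@](C)(CO[Si](C)(C)C(C)(C)C)CCC[C@]12C)S(=O)(=O)c1ccccc1 | intermediate
24 | (13R)-16,19-bis(tert-butyldimethylsilyloxy)-12-(phenylsulfonyl)-15-(trimethylsilyl)labd-8-en-14-yn-13-ol (C12 epimers) | CC(C)(C)[Si](C)(C)OC[C@](O)(C#C[Si](C)(C)C)C(CC1=C(C)CC[C@H]2[C@@](C)(CO[Si](C)(C)C(C)(C)C)CCC[C@]12C)S(=O)(=O)c1ccccc1 | intermediate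
25 | (13R)-16,19-bis(tert-butyldimethylsilyloxy)-15-(trimethylsilyl)labd-8-en-14-yn-13-ol | CC(C)(C)[Si](C)(C)OC[C@](O)(C#C[Si](C)(C)C)CCC1=C(C)CC[C@H]2[C@@](C)(CO[Si](C)(C)C(C)(C)C)CCC[C@]12C | intermediate
26 | (13R)-16,19-bis(tert-butyldimethylsilyloxy)-13-hydroxy-15-(trimethylsilyl)labd-8-en-14-yn-7-one | CC(C)(C)[Si](C)(C)OC[C@](O)(C#C[Si](C)(C)C)CCC1=C(C)C(=O)C[C@H]2[C@@](C)(CO[Si](C)(C)C(C)(C)C)CCC[C@]12C | intermediate
27 | potassium C7=C8 enolate of the (13R)-9α,13-epoxy-7-ketone | CC1=C(O[K])C[C@H]2[C@@](C)(CO[Si](C)(C)C(C)(C)C)CCC[C@]2(C)[C@@]13CC[C@](CO[Si](C)(C)C(C)(C)C)(C#C[Si](C)(C)C)O3 | intermediate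
28 | (13R)-9α,13-epoxy-16,19-bis(tert-butyldimethylsilyloxy)-15-(trimethylsilyl)labd-7-en-14-yn-7-yl acetate | CC1=C(OC(C)=O)C[C@H]2[C@@](C)(CO[Si](C)(C)C(C)(C)C)CCC[C@]2(C)[C@@]13CC[C@](CO[Si](C)(C)C(C)(C)C)(C#C[Si](C)(C)C)O3 | intermediate
29 | (13R)-7α,8α:9α,13-diepoxy-16,19-bis(tert-butyldimethylsilyloxy)-15-(trimethylsilyl)labd-14-yn-7β-yl acetate | CC(=O)O[C@@]12C[C@H]3[C@@](C)(CO[Si](C)(C)C(C)(C)C)CCC[C@]3(C)[C@@]4(CC[C@](CO[Si](C)(C)C(C)(C)C)(C#C[Si](C)(C)C)O4)[C@]1(C)O2 | intermediate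
30 | (13R)-8β-acetoxy-9α,13-epoxy-16,19-bis(tert-butyldimethylsilyloxy)-15-(trimethylsilyl)labd-14-yn-7-one | CC(=O)O[C@@]1(C)C(=O)C[C@H]2[C@@](C)(CO[Si](C)(C)C(C)(C)C)CCC[C@]2(C)[C@@]12CC[C@](CO[Si](C)(C)C(C)(C)C)(C#C[Si](C)(C)C)O2 | intermediate
31 | (13R)-8β-acetoxy-9α,13-epoxy-16,19-dihydroxylabd-14-yn-7-one | CC(=O)O[C@@]1(C)C(=O)C[C@H]2[C@@](C)(CO)CCC[C@]2(C)[C@@]12CC[C@](CO)(C#C)O2 | intermediate
32 | (13R)-8β-acetoxy-9α,13:15,16-diepoxy-19-hydroxylabd-14-en-7-one (4S,5S,8R,9S,10S,13R) | CC(=O)O[C@@]1(C)C(=O)C[C@H]2[C@@](C)(CO)CCC[C@]2(C)[C@@]12CC[C@]1(C=COC1)O2 | target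

**Step count**
Total: 21 steps. Longest linear sequence: 16 steps (steps 1–8, then 14–21); steps 9–13 make the side-chain sulfone.

**Three steps most likely to fail, each with a fallback**

Step 4. The radical-cation bicyclization has no precedent with an olefinic terminus; the final radical may be lost to cationic side reactions or give alkene mixtures. The fallback sets out from 3 and returns at 10. Alkylate the dianion of (1S,2R,5S)-8-phenylmenthyl acetoacetate with 3 to give the polyene β-keto ester F1. Cyclize it with Mn(OAc)3·2H2O, Cu(OAc)2·H2O and Yb(OTf)3 in CF3CH2OH (auxiliary-controlled oxidative radical bicyclization, exocyclic alkene by copper-mediated elimination) to the bicyclic β-keto ester F2. Methylate C4 from the α face (K2CO3, MeI) to the quaternary keto ester F3. Remove the C3 carbonyl through the tosylhydrazone F4 (catecholborane, then NaOAc) to the ester F5. Reduce with LiAlH4 to the diol F6, recovering the auxiliary, and acetylate the less hindered C11 hydroxyl (Ac2O, pyridine, 0 °C) to reach 10. The hand of the auxiliary is chosen from memory of related work and would need checking.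

Step 14. The hindered dianion may add 1,2, or the β-alkoxido sulfone may fragment before triflation. The fallback sets out from 11 and returns at 25. Cleave the acetate (K2CO3, MeOH) to the primary alcohol F7 and convert it (I2, PPh3, imidazole) into the iodide F8. Exchange with t-BuLi at −78 °C and open epoxide 18 at its CH2 terminus (BF3·OEt2) to give the exo-methylene tertiary alcohol F9. Move the exocyclic double bond into the tetrasubstituted position (RhCl3·3H2O, EtOH, 70 °C) to reach 25; some of the C7=C8 isomer is likely and would have to be separated.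

Step 18. γ-Deprotonation of the enone or retro-addition may beat cyclization and trapping. The fallback sets out from 26 and returns at 30. Luche reduction (NaBH4, CeCl3·7H2O) gives the 7β-allylic alcohol F10. Hydroxyl-directed epoxidation (VO(acac)2, t-BuOOH) gives the 8β,9β-epoxy alcohol F11. Acid (camphorsulfonic acid, cat.) triggers 5-exo opening at C9 by the C13 hydroxyl with inversion, giving the spiro-tetrahydrofuran 7β,8β-diol F12. MeC(OMe)3 with catalytic acid forms the cyclic orthoacetate F13, and aqueous AcOH opens it to the axial 8β-acetate 7β-alcohol F14. Dess–Martin oxidation then gives 30.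

Further compounds
F1 | step 4 | (1S,2R,5S)-8-phenylmenthyl (6E,10E)-12-acetoxy-6,10-dimethyl-3-oxododeca-6,10-dienoate | CC(=O)OC/C=C(\C)CC/C=C(\C)CCC(=O)CC(=O)O[C@H]1C[C@@H](C)CC[C@@H]1C(C)(C)c1ccccc1
F2 | step 4 | bicyclic β-keto ester (3-oxo, 4-CO2-phenylmenthyl, 8(17)-ene, 9β-CH2OAc; C4 enolisable) | CC(=O)OC[C@H]1C(=C)CC[C@H]2C(C(=O)CC[C@]12C)C(=O)O[C@H]1C[C@@H](C)CC[C@@H]1C(C)(C)c1ccccc1
F3 | step 4 | 4α-methyl-3-oxo-4β-carboxylate (8-phenylmenthyl ester) | CC(=O)OC[C@H]1C(=C)CC[C@H]2[C@@](C)(C(=O)O[C@H]3C[C@@H](C)CC[C@@H]3C(C)(C)c3ccccc3)C(=O)CC[C@]12C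
F4 | step 4 | C3 tosylhydrazone of F3 | CC(=O)OC[C@H]1C(=C)CC[C@H]2[C@@](C)(C(=O)O[C@H]3C[C@@H](C)CC[C@@H]3C(C)(C)c3ccccc3)C(=NNS(=O)(=O)c3ccc(C)cc3)CC[C@]12C
F5 | step 4 | C3-deoxygenated 4β-carboxylate (8-phenylmenthyl ester) | CC(=O)OC[C@H]1C(=C)CC[C@H]2[C@@](C)(C(=O)O[C@H]3C[C@@H](C)CC[C@@H]3C(C)(C)c3ccccc3)CCC[C@]12C
F6 | step 4 | 11,19-diol (8(17)-ene) | OC[C@H]1C(=C)CC[C@H]2[C@@](C)(CO)CCC[C@]12C
F7 | step 14 | C11 alcohol from 11 | OC[C@H]1C(=C)CC[C@H]2[C@@](C)(CO[Si](C)(C)C(C)(C)C)CCC[C@]12C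
F8 | step 14 | C11 iodide | IC[C@H]1C(=C)CC[C@H]2[C@@](C)(CO[Si](C)(C)C(C)(C)C)CCC[C@]12C
F9 | step 14 | (13R)-16,19-bis(tert-butyldimethylsilyloxy)-15-(trimethylsilyl)labd-8(17)-en-14-yn-13-ol | CC(C)(C)[Si](C)(C)OC[C@](O)(C#C[Si](C)(C)C)CC[C@H]1C(=C)CC[C@H]2[C@@](C)(CO[Si](C)(C)C(C)(C)C)CCC[C@]12C
F10 | step 18 | (13R)-16,19-bis(tert-butyldimethylsilyloxy)-15-(trimethylsilyl)labd-8-en-14-yne-7β,13-diol | CC(C)(C)[Si](C)(C)OC[C@](O)(C#C[Si](C)(C)C)CCC1=C(C)[C@@H](O)C[C@H]2[C@@](C)(CO[Si](C)(C)C(C)(C)C)CCC[C@]12C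
F11 | step 18 | (13R)-8β,9β-epoxy-16,19-bis(tert-butyldimethylsilyloxy)-15-(trimethylsilyl)labd-14-yne-7β,13-diol | CC(C)(C)[Si](C)(C)OC[C@](O)(C#C[Si](C)(C)C)CC[C@]12O[C@@]1(C)[C@@H](O)C[C@H]3[C@@](C)(CO[Si](C)(C)C(C)(C)C)CCC[C@]23C
F12 | step 18 | (13R)-9α,13-epoxy-16,19-bis(tert-butyldimethylsilyloxy)-15-(trimethylsilyl)labd-14-yne-7β,8β-diol | O[C@@]1(C)[C@@H](O)C[C@H]2[C@@](C)(CO[Si](C)(C)C(C)(C)C)CCC[C@]2(C)[C@@]12CC[C@](CO[Si](C)(C)C(C)(C)C)(C#C[Si](C)(C)C)O2
F13 | step 18 | 7β,8β-cyclic methyl orthoacetate of F12 (orthoester carbon as a mixture) | COC1(C)O[C@@]2(C)[C@@H](O1)C[C@H]3[C@@](C)(CO[Si](C)(C)C(C)(C)C)CCC[C@]3(C)[C@@]24CC[C@](CO[Si](C)(C)C(C)(C)C)(C#C[Si](C)(C)C)O4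
F14 | step 18 | (13R)-8β-acetoxy-9α,13-epoxy-16,19-bis(tert-butyldimethylsilyloxy)-15-(trimethylsilyl)labd-14-yn-7β-ol | CC(=O)O[C@@]1(C)[C@@H](O)C[C@H]2[C@@](C)(CO[Si](C)(C)C(C)(C)C)CCC[C@]2(C)[C@@]12CC[C@](CO[Si](C)(C)C(C)(C)C)(C#C[Si](C)(C)C)O2
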